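Remark on the chemistry: positions are numbered as in germacranolides (ring carbons C1–C10; C11–C13 lactone carbons, C12 the carbonyl), TBS = tert-butyldimethylsilyl, TIPS = triisopropylsilyl, PMB = 4-methoxybenzyl, and compounds 1, 2, 5 and 6 are taken as commercial.

## Analysis of the target

Compound 35 is a germacranolide: a ten-membered carbocycle C1–C10 with an α-methylene-γ-butyrolactone fused trans across C6 (oxygen) and C7 (carbon). The ring carries five stereocentres. C6, C7 and C8 form a contiguous triad (C6–O and C7–C11 trans, C7–C11 and C8–O cis). C10 is a tertiary methyl carbinol whose hydroxyl is anti to the C8 oxygen. C3 is an allylic carbinol remote from the triad. The only ring alkene, C4=C5, is trisubstituted, Z in the ring sense (C3 and C6 cis) and flanked by two allylic oxygens.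

The sensitive groups are the α-methylene lactone (Michael acceptor, and able to translactonise onto a free C8 hydroxyl), the isobutyrate, the tertiary alcohol and the two allylic C–O bonds. The hard parts are the medium ring (entropy, transannular strain), the Z alkene geometry and C3.

The strategy rests on one feature: the sequence O–C10–C1–C2–C3–C4=C5, with a bond restored between C5 and C10, is the 3-oxido-1,5-diene C2=C1–C10(O)–C5–C4=C3. A cyclohexanol (ring B: C5–C10) bearing a vinyl group on C10 and an enol ether on C5 can therefore deliver the ten-membered ring, the C4=C5 alkene and the C3 stereocentre in one oxy-Cope shift, with C6, C7 and C8 already set on ring B.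

## Retrosynthetic reasoning

**35 ⇒ 34 ⇒ 33 ⇒ 32.** The C3 protecting group and the C8 ester C–O bond are cut last. An ester with an α-hydrogen would not survive the enolate step that makes C11=C13, and C3–OH must stay masked so that only C8–OH is acylated. This leads back to the C8 silyl ether 32.

**32 ⇒ 29.** C11=C13 is cut (aminomethylation and elimination). The saturated lactone 29 tolerates the preceding oxidation, which the methylene lactone would not.

**29 ⇒ 26 ⇒ 25.** The lactone C12–O6 bond is cut to a 1,4-diol (26). Oxidation of the primary alcohol closes the five-membered lactol onto C6–OH. C8 stays silylated so that the lactone cannot form toward C8. Diol 26 comes from 25 by removing two silyl groups of equal lability.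

**25 ⇒ 24.** The C10–methyl bond is cut. The ketone 24 is exactly what the ring expansion delivers, so the tertiary carbinol costs one step.

**24 ⇒ 21.** This is the key disconnection: C2–C3 is cut and C5–C10 is restored. It gives the ring B cyclohexanol 21 with a C10 vinyl group and a C5 (E)-enol ether. The forward reaction must form the Z C4=C5 alkene and transfer chirality from C5 to C3.

**21 ⇒ 20 ⇒ 18.** The enol ether C3–O bond is cut at the vinyl iodide 20. A C(sp2)–O coupling transmits alkene geometry, whereas a dehydration or an alkoxymethylenation would not control E/Z of a trisubstituted enol ether. Iodide 20 comes from the terminal alkyne 18 by syn-carbometalation, which places the C4 methyl and fixes E.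

**18 ⇒ 17 ⇒ 16 ⇒ 14.** The vinyl group (C1=C2) is traced to a hydroxymethyl group through a spiro-epoxide and a one-carbon ylide homologation. The C10–O bond is never broken, and an α-hydroxy aldehyde is avoided.

**14 ⇒ 13 ⇒ 12.** The C4–C5 bond is cut as the anti opening of a C5–C10 epoxide by an acetylide. One stereospecific event gives the alkynyl group anti to the C10 oxygen (hence cis to the future vinyl group) and cis to the C6 oxygen. Adding a vinyl nucleophile to an α-alkenyl C10 ketone would favour the wrong (trans) dialkenyl carbinol and would pass through an epimerisable β-alkoxy ketone. The epoxide face in 13 is set by the C8 hydroxyl of 12.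

**12 ⇒ 11 ⇒ 9 ⇒ 8.** The C8 oxygen is traced to a nitro group (Nef reaction, then hydride delivery trans to the C7 side chain). The ester of 8 is reduced first so that the ketone is never conjugated through to an ester.

**8 ⇒ 4 + 5 + 6 (via 7).** Ring B is cut at C6–C7, C8–C9 and C5=C10: an enamine Michael addition sets C6 and C7, and a nitronate Michael addition followed by an intramolecular Horner–Wadsworth–Emmons reaction closes the ring.

**4 ⇒ 1 + 2.** The nitroalkene is cut at its C=C bond (Henry reaction and dehydration).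

## Alternatives that were turned down

**Alternative 1:** C4–C5 and C1–C10 are cut. Forward, a [2+2] photocycloaddition of the ring B enone A2 with methyl cyclobut-1-ene-1-carboxylate A3 gives the tricyclic adduct A1, whose bicyclo[2.2.0]hexane is later opened thermally to a ten-membered 1(10),4-diene.
- For: two C–C bonds are made in one step from small pieces, and ring strain drives the opening. Up to the carbon skeleton this is shorter than the chosen route.
- Against: head-to-head regiochemistry and facial selectivity of the photoaddition are not secured. The opening can also cleave C2–C3 (divinylcyclohexane) and does not fix a Z C4=C5 geometry. A1 lacks the C3 oxygen, carries an ester where the C4 methyl must be, and leads to a C1=C10 alkene where the tertiary carbinol is needed.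
- Comparison: several stereo-uncontrolled redox corrections follow the ring opening. The chosen route sets C3 and the alkene geometry in the ring-forming step and ends at the C10 ketone.

**Alternative 2:** C3–C4 is cut. Forward, an intramolecular Nozaki–Hiyama–Kishi reaction of the seco (Z)-vinyl iodide aldehyde A5 closes the ring to A4, the C10 triethylsilyl ether of the target.
- For: the Z geometry is fixed beforehand in the iodide, the reaction tolerates lactone, ester and methylene group, and the target is one deprotection away. On lateness, convergence and chemoselectivity this is stronger than the chosen route.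
- Against: a ten-membered closure fights entropy and transannular strain (high dilution, large excess of chromium salt). The C3 configuration would be decided only by the macrocyclic transition-state conformation. A5 is an open chain with four stereocentres, including an acyclic tertiary carbinol remote from C8, and carries the methylene lactone through many steps.
- Comparison: the chosen route builds its stereocentres on a six-membered ring, needs no dilution, and sets C3 by chirality transfer.

**Alternative 3:** the ten-membered ring is traced to the lactone-fused cis-decalin epoxy alcohol A7. Forward, a Lewis-acid-triggered Grob fragmentation (C10 alkoxide pushes, C5–C10 breaks, the epoxide opens at C4) gives the hydroxy keto lactone A6.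
- For: the fragmentation is stereospecific (anti-periplanar), so the Z alkene and C3 follow rigidly from the decalin. On certainty of alkene geometry this is stronger than the chosen route, which relies on a preference between two chair transition states.
- Against: A7 needs seven stereocentres on a cis-decalin, four of them (C3, C4, C5, C10) only to be destroyed or relayed. The epoxy alcohol can instead undergo transannular ether formation or a semipinacol shift. A6 holds ketone and lactone together, so the methyl addition must discriminate.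
- Comparison: the chosen route also cleaves C5–C10 of a cyclohexanol, but from a monocyclic ring B with three permanent stereocentres, and it forms C2–C3 in the same step, so the precursor is much shorter.

Key step: step 13

## Route

Step 1
Reactants: 1 3-(tert-butyldimethylsilyloxy)propanal; 2 nitromethane
Product: 4 (E)-tert-butyldimethyl(4-nitrobut-3-enyloxy)silane, via nitro alcohol 3 (not isolated)
Conditions: MeNO2 (excess), Et3N (cat.), 0 °C to rt; then MsCl, Et3N, CH2Cl2, 0 °C
Reagents that add atoms: none
Why: Henry reaction followed by mesylation and E1cB elimination; the conjugated E nitroalkene is the thermodynamic product.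

Step 2
Reactants: 5 (tert-butyldimethylsilyloxy)acetaldehyde; 4 (E)-nitroalkene; 6 ethyl 2-(diethoxyphosphoryl)acrylate
Product: 8 ethyl (3R,4R)-3-(TBS-oxy)-4-[2-(TBS-oxy)ethyl]-5-nitrocyclohex-1-ene-1-carboxylate (C8 nitro epimers), via nitro aldehyde 7 (not isolated)
Conditions: (R)-diphenylprolinol trimethylsilyl ether (10 mol%), ClCH2CO2H (20 mol%), CH2Cl2, rt; then 6, Cs2CO3, 0 °C; then EtOH, rt
Reagents that add atoms: none
Why: Enamine-catalysed Michael addition to the nitroalkene (syn adduct through the synclinal transition state, on the enamine face away from the diphenylsilyloxymethyl group) sets C6 and C7; on the standard shielding model the (R) catalyst gives the required (2S,3R) aldehyde 7. The nitronate then adds to the vinylphosphonate and an intramolecular Horner–Wadsworth–Emmons reaction closes ring B with the C5=C10 alkene; the nitro-bearing C8 is formed as a mixture, which is irrelevant.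

Step 3
Reactants: 8 cyclohexene ester
Product: 9 [(3R,4R)-3-(TBS-oxy)-4-[2-(TBS-oxy)ethyl]-5-nitrocyclohex-1-en-1-yl]methanol
Conditions: i-Bu2AlH, CH2Cl2, −78 °C
Reagents that add atoms: none
Why: 1,2-Reduction of the enoate to the allylic alcohol, done before the Nef reaction so that the coming ketone is not vinylogously activated by an ester and no later hydride meets a conjugate acceptor.

Step 4
Reactants: 9 nitro allylic alcohol
Product: 11 3-(hydroxymethyl)-5-(TBS-oxy)-6-[2-(TBS-oxy)ethyl]cyclohex-3-en-1-one (C6 and C7 as in 9), via sodium nitronate 10 (not isolated)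
Conditions: NaOMe, MeOH, 0 °C; then TiCl3, NH4OAc, H2O, rt
Reagents that add atoms: water, O
Why: Reductive Nef reaction: trivalent titanium reduces the nitronate to the imine, which hydrolyses at pH 5–6, so the β-silyloxy β,γ-unsaturated ketone never meets base. C7 is already the more stable epimer (trans to the C6 oxygen) and should not drift.

Step 5
Reactants: 11 ketone
Product: 12 (1R,5R,6R)-5-(TBS-oxy)-6-[2-(TBS-oxy)ethyl]-3-(hydroxymethyl)cyclohex-3-en-1-ol
Conditions: LiBH(s-Bu)3, THF, −78 °C; then NaOH, H2O2
Reagents that add atoms: none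
Why: Bulky-hydride reduction of an α-substituted cyclohexanone: attack from the equatorial side, past the pseudo-equatorial C7 side chain, gives the axial C8 alcohol cis to that chain.

Step 6
Reactants: 12 diol
Product: 13 C5–C10 epoxide of 12 (oxirane oxygen cis to C8–OH, trans to C6–OTBS)
Conditions: VO(acac)2 (cat.), t-BuOOH, CH2Cl2, 0 °C to rt
Reagents that add atoms: tert-butyl hydroperoxide, CC(C)(C)OO
Why: Hydroxyl-directed epoxidation: the vanadium peroxide held by the pseudo-axial homoallylic C8–OH (and the allylic CH2OH) delivers oxygen to the face syn to C8–OH, which is also the face away from the allylic C6 silyl ether.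

Step 7
Reactants: 13 epoxy diol
Product: 14 ring B triol with C10 (OH, CH2OH), C5 trimethylsilylethynyl (trans to C10–OH, cis to C6–OTBS), C8 OH
Conditions: Me3SiC≡CH, n-BuLi, toluene, −78 to 0 °C; Et2AlCl; then 13, 0 °C to rt
Reagents that add atoms: ethynyltrimethylsilane, C#C[Si](C)(C)C
Why: Alkynylalane opening of a 2,3-epoxy alcohol at C3 (here C5): SN2 with inversion, trans-diaxial (Fürst–Plattner) in the half-chair that keeps the C6 and C7 substituents equatorial, while quaternary C10 is blocked. This sets C5 anti to the C10 oxygen and therefore cis to the C6 oxygen; the C10–O bond is retained.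

Step 8
Reactants: 14 triol
Product: 16 spiro-epoxide (C10–O–CH2 oxirane) with C5 ethynyl and C8 OH, via primary tosylate 15 (not isolated)
Conditions: TsCl, Et3N, Bu2SnO (cat.), CH2Cl2, 0 °C to rt; then K2CO3, MeOH, rt
Reagents that add atoms: none
Why: Stannylene-mediated sulfonylation selects the primary hydroxyl of the 1,2-diol; the tertiary alkoxide then closes the oxirane (3-exo-tet) with its C–O bond intact, and the same methanolic carbonate removes the alkynyl silyl group.

Step 9
Reactants: 16 spiro-epoxide
Product: 17 C10 vinyl carbinol (C5 ethynyl, C8 OH)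
Conditions: Me3S+ I−, n-BuLi, THF, −10 °C to rt
Reagents that add atoms: trimethylsulfonium iodide, C[S+](C)C.[I-]
Why: One-carbon homologation of an epoxide to an allylic alcohol: the sulfonium ylide opens the oxirane at CH2 and a second equivalent induces elimination of dimethyl sulfide. The lithium counter-ion and low temperature keep the resulting enynyl alkoxide from rearranging.

Step 10
Reactants: 17 diol
Product: 18 C8 triisopropylsilyl ether of 17
Conditions: i-Pr3SiOTf, 2,6-lutidine, CH2Cl2, −78 to −20 °C
Reagents that add atoms: triisopropylsilyl trifluoromethanesulfonate, CC(C)[Si](C(C)C)(C(C)C)OS(=O)(=O)C(F)(F)F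
Why: Silylation of the secondary alcohol is much faster than that of the tertiary carbinol; TIPS is chosen to outlast the TBS ethers and to resist O-to-O migration toward the later C10 alkoxide.

Step 11
Reactants: 18 terminal alkyne
Product: 20 (E)-vinyl iodide (C5–C(CH3)=CH–I), via alkenylalane 19 (not isolated)
Conditions: Me3Al, Cp2ZrCl2, ClCH2CH2Cl, 0 °C to rt; then I2, THF, −30 °C
Reagents that add atoms: trimethylaluminium, C[Al](C)C; iodine, II
Why: Zirconium-catalysed syn-carboalumination places methyl on the internal carbon (C4) and aluminium on the terminus; iodinolysis with retention gives the E iodide (ring carbon C5 and iodine trans). The tertiary hydroxyl is carried as its aluminium alkoxide.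

Step 12
Reactants: 20 vinyl iodide
Product: 21 (1R,2S,3S,4R,5R)-3-(TBS-oxy)-4-[2-(TBS-oxy)ethyl]-2-[(E)-1-(PMB-oxy)prop-1-en-2-yl]-5-(TIPS-oxy)-1-vinylcyclohexan-1-ol
Conditions: CuI (10 mol%), 3,4,7,8-tetramethyl-1,10-phenanthroline (20 mol%), Cs2CO3, 4-MeOC6H4CH2OH, toluene, 80 °C
Reagents that add atoms: 4-methoxybenzyl alcohol, COc1ccc(CO)cc1
Why: Copper-catalysed Ullmann-type C–O coupling of a vinyl iodide with a primary alcohol proceeds with retention of alkene geometry, giving the E enol ether; the hindered tertiary hydroxyl should not compete.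

Step 13
Reactants: 21 divinylcyclohexanol
Product: 24 ten-membered (4Z)-10-ketone with C3 OPMB and C6 OTBS and C7 CH2CH2OTBS and C8 OTIPS, via potassium alkoxide 22 (not isolated), via potassium enolate 23 (not isolated)
Conditions: KH, 18-crown-6, THF, 0 °C to rt; then aq. NH4Cl, −78 °C
Reagents that add atoms: none
Why: KH with the crown ether gives the ion-separated alkoxide 22, whose oxyanion weakens the allylic C5–C10 bond and drives a concerted suprafacial [3,3] shift: C2 of the vinyl group bonds to C3 of the enol ether while C5–C10 breaks, giving the Δ1(10) enolate 23 and, on cold protonation, ketone 24. The closest known reaction type is the anionic oxy-Cope ring expansion of 1,2-dialkenylcyclohexanols to cyclodec-5-enones, which tolerates enol ether termini. The ten-membered ring is not closed end to end but arises by a four-carbon ring expansion of ring B through a six-membered chair array (C2, C1, C10, C5, C4, C3). Because the two alkenyl groups are cis on ring B, a chair must make one of the two new ring double bonds E and the other Z; in the conformer with the C10 vinyl group axial and the alkoxide and the C5 alkenyl group equatorial, C6 is axial on the chair, so C4=C5 becomes Z and the E bond falls into the enolate, where protonation erases it. C3 is set by chirality transfer from C5 (the new bond forms on the face of the allyl unit from which C10 departs) together with the E enol ether, which keeps the PMB-oxy group equatorial and C3–H toward C6. The selectivity needed is this chair over the ring-flipped chair (C5 alkenyl and alkoxide axial), which would give the E alkene and the C3 epimer; that chair carries a syn-diaxial contact between the bare alkoxide and the C8 TIPS-oxy group and an axial branched alkenyl group, whereas the vinyl/C6-oxygen contact of the productive chair is relieved as C5–C10 stretches. Boat transition states would require ring B to eclipse C5–C10 and are not expected to compete. The regiodefined enolate has no β-leaving group, so a cold quench avoids elimination of the C8 oxygen.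

Step 14
Reactants: 24 ketone
Product: 25 C10 tertiary methyl carbinol (C10–OH anti to C8–O)
Conditions: CeCl3, MeMgBr, THF, −78 °C
Reagents that add atoms: methylmagnesium bromide, C[Mg]Br
Why: Organocerium 1,2-addition suppresses enolisation and β-elimination. The carbonyl oxygen should lie anti to the C8 silyloxy dipole (dipole-minimised 1,3-model) and the methyl group should enter from the ring periphery, giving the 1,3-anti carbinol.

Step 15
Reactants: 25 tris-silyl ether
Product: 26 C6,C12-diol (C8 OTIPS and C3 OPMB retained)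
Conditions: HF·pyridine, pyridine, THF, 0 °C to rt
Reagents that add atoms: none
Why: Buffered HF cleaves the primary and the secondary TBS ethers much faster than the secondary TIPS ether (selective desilylation by silicon bulk).

Step 16
Reactants: 26 diol
Product: 29 trans-fused 6,12-lactone (saturated at C11), via hydroxy aldehyde 27 (not isolated), via lactol 28 (not isolated)
Conditions: TEMPO (cat.), PhI(OAc)2, CH2Cl2, rt
Reagents that add atoms: none
Why: Oxoammonium oxidation selects the primary alcohol; the aldehyde closes onto C6–OH as the five-membered lactol, which is oxidised on to the lactone (oxidative lactonisation of a 1,4-diol). C8 is silylated, so only the 6,12-lactone can form.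

Step 17
Reactants: 29 lactone
Product: 32 α-methylene lactone (C8 OTIPS and C3 OPMB), via Mannich base 30 (not isolated), via ammonium iodide 31 (not isolated)
Conditions: LiN(i-Pr)2 (3 equiv), THF, −78 °C; CH2=NMe2+ I−, −78 to 0 °C; then MeI, MeOH, rt; then aq. NaHCO3
Reagents that add atoms: N,N-dimethylmethyleneiminium iodide, C=[N+](C)C.[I-]
Why: Mannich aminomethylation of the lactone enolate, quaternisation and E1cB elimination; the extra base covers the tertiary alkoxide, and no other enolisable carbonyl is present at this stage.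

Step 18
Reactants: 32 silyl ether
Product: 33 C8 alcohol
Conditions: HF·pyridine, THF, 0 °C to rt
Reagents that add atoms: none
Why: Fluoride-mediated desilylation under non-basic conditions, chosen so that the freed C8 hydroxyl neither translactonises nor adds to the methylene lactone.

Step 19
Reactants: 33 alcohol
Product: 34 C8 isobutyrate (C3 OPMB)
Conditions: (i-PrCO)2O, Et3N, DMAP (cat.), CH2Cl2, 0 °C
Reagents that add atoms: isobutyric anhydride, CC(C)C(=O)OC(=O)C(C)C
Why: DMAP-catalysed acylation of the only secondary hydroxyl; the tertiary C10 carbinol is inert under these conditions.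

Step 20
Reactants: 34 PMB ether
Product: 35 CNP0163972.1
Conditions: DDQ, CH2Cl2, pH 7 buffer, 0 °C
Reagents that add atoms: none
Why: Oxidative PMB cleavage (benzylic hydride abstraction, hydrolysis of the oxocarbenium ion) leaves ester, lactone and tertiary alcohol untouched.

## Compound list

1 | 3-(tert-butyldimethylsilyloxy)propanal | O=CCCO[Si](C)(C)C(C)(C)C | starting material
2 | nitromethane | C[N+](=O)[O-] | starting material
3 | 4-(tert-butyldimethylsilyloxy)-1-nitrobutan-2-ol (racemic) | [O-][N+](=O)CC(O)CCO[Si](C)(C)C(C)(C)C | intermediate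
4 | (E)-tert-butyldimethyl(4-nitrobut-3-enyloxy)silane | [O-][N+](=O)/C=C/CCO[Si](C)(C)C(C)(C)C | intermediate
5 | (tert-butyldimethylsilyloxy)acetaldehyde | O=CCO[Si](C)(C)C(C)(C)C | starting material
6 | ethyl 2-(diethoxyphosphoryl)acrylate | C=C(C(=O)OCC)P(=O)(OCC)OCC | starting material
7 | (2S,3R)-2,5-bis(tert-butyldimethylsilyloxy)-3-(nitromethyl)pentanal | O=C[C@@H](O[Si](C)(C)C(C)(C)C)[C@H](CCO[Si](C)(C)C(C)(C)C)C[N+](=O)[O-] | intermediate
8 | ethyl (3R,4R)-3-(TBS-oxy)-4-[2-(TBS-oxy)ethyl]-5-nitrocyclohex-1-ene-1-carboxylate (C5-nitro epimers) | CCOC(=O)C1=C[C@@H](O[Si](C)(C)C(C)(C)C)[C@H](CCO[Si](C)(C)C(C)(C)C)C([N+](=O)[O-])C1 | intermediate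
9 | [(3R,4R)-3-(TBS-oxy)-4-[2-(TBS-oxy)ethyl]-5-nitrocyclohex-1-en-1-yl]methanol | OCC1=C[C@@H](O[Si](C)(C)C(C)(C)C)[C@H](CCO[Si](C)(C)C(C)(C)C)C([N+](=O)[O-])C1 | intermediate
10 | sodium nitronate of 9 | OCC1=C[C@@H](O[Si](C)(C)C(C)(C)C)[C@H](CCO[Si](C)(C)C(C)(C)C)C(=[N+]([O-])[O-])C1.[Na+] | intermediate
11 | 3-(hydroxymethyl)-5-(TBS-oxy)-6-[2-(TBS-oxy)ethyl]cyclohex-3-en-1-one (C6, C7 as in 9) | OCC1=C[C@@H](O[Si](C)(C)C(C)(C)C)[C@H](CCO[Si](C)(C)C(C)(C)C)C(=O)C1 | intermediate
12 | (1R,5R,6R)-5-(TBS-oxy)-6-[2-(TBS-oxy)ethyl]-3-(hydroxymethyl)cyclohex-3-en-1-ol | OCC1=C[C@@H](O[Si](C)(C)C(C)(C)C)[C@H](CCO[Si](C)(C)C(C)(C)C)[C@H](O)C1 | intermediate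
13 | C5–C10 epoxide of 12, oxirane oxygen cis to C8–OH | OC[C@@]12O[C@@H]1[C@@H](O[Si](C)(C)C(C)(C)C)[C@H](CCO[Si](C)(C)C(C)(C)C)[C@H](O)C2 | intermediate
14 | ring B triol: C10 (OH, CH2OH), C5 trimethylsilylethynyl, C6 OTBS, C7 CH2CH2OTBS, C8 OH | OC[C@]1(O)C[C@@H](O)[C@@H](CCO[Si](C)(C)C(C)(C)C)[C@H](O[Si](C)(C)C(C)(C)C)[C@@H]1C#C[Si](C)(C)C | intermediate
15 | primary 4-methylbenzenesulfonate of 14 | Cc1ccc(cc1)S(=O)(=O)OC[C@]2(O)C[C@@H](O)[C@@H](CCO[Si](C)(C)C(C)(C)C)[C@H](O[Si](C)(C)C(C)(C)C)[C@@H]2C#C[Si](C)(C)C | intermediate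
16 | C10 spiro-oxirane with C5 ethynyl and C8 OH | C1O[C@]12C[C@@H](O)[C@@H](CCO[Si](C)(C)C(C)(C)C)[C@H](O[Si](C)(C)C(C)(C)C)[C@@H]2C#C | intermediate
17 | C10 vinyl carbinol with C5 ethynyl and C8 OH | C=C[C@]1(O)C[C@@H](O)[C@@H](CCO[Si](C)(C)C(C)(C)C)[C@H](O[Si](C)(C)C(C)(C)C)[C@@H]1C#C | intermediate
18 | C8 triisopropylsilyl ether of 17 | C=C[C@]1(O)C[C@@H](O[Si](C(C)C)(C(C)C)C(C)C)[C@@H](CCO[Si](C)(C)C(C)(C)C)[C@H](O[Si](C)(C)C(C)(C)C)[C@@H]1C#C | intermediate
19 | (E)-alkenyl(dimethyl)alane, C10 dimethylaluminium alkoxide | C=C[C@]1(O[Al](C)C)C[C@@H](O[Si](C(C)C)(C(C)C)C(C)C)[C@@H](CCO[Si](C)(C)C(C)(C)C)[C@H](O[Si](C)(C)C(C)(C)C)[C@@H]1/C(C)=C/[Al](C)C | intermediate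
20 | (E)-vinyl iodide: C5 (E)-1-iodoprop-1-en-2-yl | C=C[C@]1(O)C[C@@H](O[Si](C(C)C)(C(C)C)C(C)C)[C@@H](CCO[Si](C)(C)C(C)(C)C)[C@H](O[Si](C)(C)C(C)(C)C)[C@@H]1/C(C)=C/I | intermediate
21 | (1R,2S,3S,4R,5R)-3-(TBS-oxy)-4-[2-(TBS-oxy)ethyl]-2-[(E)-1-(PMB-oxy)prop-1-en-2-yl]-5-(TIPS-oxy)-1-vinylcyclohexan-1-ol | C=C[C@]1(O)C[C@@H](O[Si](C(C)C)(C(C)C)C(C)C)[C@@H](CCO[Si](C)(C)C(C)(C)C)[C@H](O[Si](C)(C)C(C)(C)C)[C@@H]1/C(C)=C/OCc2ccc(OC)cc2 | intermediate
22 | potassium alkoxide of 21 | C=C[C@]1([O-])C[C@@H](O[Si](C(C)C)(C(C)C)C(C)C)[C@@H](CCO[Si](C)(C)C(C)(C)C)[C@H](O[Si](C)(C)C(C)(C)C)[C@@H]1/C(C)=C/OCc2ccc(OC)cc2.[K+] | intermediate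
23 | potassium Δ1(10)-enolate of 24 (E enolate, Z C4=C5) | CC(C)(C)[Si](C)(C)O[C@@H]1/C=C(/C)[C@@H](OCc2ccc(OC)cc2)C/C=C(\[O-])C[C@@H](O[Si](C(C)C)(C(C)C)C(C)C)[C@H]1CCO[Si](C)(C)C(C)(C)C.[K+] | intermediate
24 | ten-membered (4Z)-10-ketone: C3 OPMB, C6 OTBS, C7 CH2CH2OTBS, C8 OTIPS | CC(C)(C)[Si](C)(C)O[C@@H]1/C=C(/C)[C@@H](OCc2ccc(OC)cc2)CCC(=O)C[C@@H](O[Si](C(C)C)(C(C)C)C(C)C)[C@H]1CCO[Si](C)(C)C(C)(C)C | intermediate
25 | C10 tertiary methyl carbinol of 24 | CC(C)(C)[Si](C)(C)O[C@@H]1/C=C(/C)[C@@H](OCc2ccc(OC)cc2)CC[C@](C)(O)C[C@@H](O[Si](C(C)C)(C(C)C)C(C)C)[C@H]1CCO[Si](C)(C)C(C)(C)C | intermediate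
26 | C6,C12-diol (C3 OPMB, C8 OTIPS, C10 OH) | O[C@@H]1/C=C(/C)[C@@H](OCc2ccc(OC)cc2)CC[C@](C)(O)C[C@@H](O[Si](C(C)C)(C(C)C)C(C)C)[C@H]1CCO | intermediate
27 | C12 aldehyde of 26 | O[C@@H]1/C=C(/C)[C@@H](OCc2ccc(OC)cc2)CC[C@](C)(O)C[C@@H](O[Si](C(C)C)(C(C)C)C(C)C)[C@H]1CC=O | intermediate
28 | 6,12-lactol | C1C(O)O[C@@H]2/C=C(/C)[C@@H](OCc3ccc(OC)cc3)CC[C@](C)(O)C[C@@H](O[Si](C(C)C)(C(C)C)C(C)C)[C@@H]12 | intermediate
29 | 6,12-lactone, C11 saturated | C1C(=O)O[C@@H]2/C=C(/C)[C@@H](OCc3ccc(OC)cc3)CC[C@](C)(O)C[C@@H](O[Si](C(C)C)(C(C)C)C(C)C)[C@@H]12 | intermediate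
30 | C11 dimethylaminomethyl lactone | CN(C)CC1C(=O)O[C@@H]2/C=C(/C)[C@@H](OCc3ccc(OC)cc3)CC[C@](C)(O)C[C@@H](O[Si](C(C)C)(C(C)C)C(C)C)[C@@H]12 | intermediate
31 | C11 trimethylammoniomethyl lactone iodide | C[N+](C)(C)CC1C(=O)O[C@@H]2/C=C(/C)[C@@H](OCc3ccc(OC)cc3)CC[C@](C)(O)C[C@@H](O[Si](C(C)C)(C(C)C)C(C)C)[C@@H]12.[I-] | intermediate
32 | α-methylene lactone, C3 OPMB, C8 OTIPS | C=C1C(=O)O[C@@H]2/C=C(/C)[C@@H](OCc3ccc(OC)cc3)CC[C@](C)(O)C[C@@H](O[Si](C(C)C)(C(C)C)C(C)C)[C@@H]12 | intermediate
33 | α-methylene lactone, C3 OPMB, C8 OH | C=C1C(=O)O[C@@H]2/C=C(/C)[C@@H](OCc3ccc(OC)cc3)CC[C@](C)(O)C[C@@H](O)[C@@H]12 | intermediate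
34 | C3 PMB ether of the target | C=C1C(=O)O[C@@H]2/C=C(/C)[C@@H](OCc3ccc(OC)cc3)CC[C@](C)(O)C[C@@H](OC(=O)C(C)C)[C@@H]12 | intermediate
35 | CNP0163972.1 | C=C1C(=O)O[C@@H]2/C=C(/C)[C@@H](O)CC[C@](C)(O)C[C@@H](OC(=O)C(C)C)[C@@H]12 | target

## Step count and least certain steps

Total: 20 steps. Longest linear sequence: 20 steps (from 1); compounds 2, 5 and 6 enter along the way.

**Step 13 (key step).** The most likely failure is loss of Z selectivity: reaction through the ring-flipped chair would give the E alkene and the C3 epimer. Minor risks are O-to-O silyl migration toward the alkoxide and heterolytic fragmentation–recombination that erodes chirality transfer. Fallback, from 21: silylate the tertiary hydroxyl (Me3Si-imidazole) to the trimethylsilyl ether F1 and run the neutral thermal siloxy-Cope rearrangement (about 200 °C, sealed, base-washed glass) to the ring-expanded trimethylsilyl enol ether F2. There the bulky C10 silyloxy group cannot sit axial next to the C8 TIPS-oxy group, which biases ring B sterically toward the productive chair. Mild methanolysis (K2CO3, MeOH, 0 °C) returns to the route at 24.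

**Step 14.** Methyl addition to a conformationally mobile ten-membered ketone may show poor or reversed facial selectivity. Fallback, from 24: Petasis methylenation (Cp2TiMe2, toluene, 65 °C) to the exocyclic alkene F3, then Mukaiyama hydration (Mn(dpm)3, PhSiH3, O2, i-PrOH). Oxygen, not carbon, is then delivered from the ring periphery to the tertiary radical, which is the complementary facial sense. The route is rejoined at 25.

**Step 7.** The aluminium Lewis acid may ionise the tertiary C10–O bond (hydride or alkyl shift, attack at C10), or the opening next to the C6 silyloxy group may be sluggish. Fallback, from 13: mask both hydroxyls as triethylsilyl ethers (Et3SiOTf, 2,6-lutidine) to F4, and open the epoxide under purely basic SN2 conditions with LiC≡CH·H2NCH2CH2NH2 in DMSO to the ethynyl carbinol F5. Cleave the triethylsilyl groups (pyridinium tosylate, MeOH) to the terminal alkyne triol F6, form its primary tosylate F7 and close with K2CO3 in MeOH as in step 8. The route is rejoined at 16.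

**Step 12.** Coupling at the hindered trisubstituted iodide may be slow, so that protodeiodination competes; at 80 °C with carbonate, a premature alkoxide-triggered rearrangement of 21 is also possible. Fallback, from 20: Miyaura borylation (PdCl2(dppf), B2pin2, KOAc, DMSO, 50 °C) to the (E)-alkenyl pinacol boronate F8, then oxidative Chan–Lam coupling with 4-methoxybenzyl alcohol (Cu(OAc)2, Et3N, 4 Å sieves, air, rt). This forms the same enol ether at room temperature with retention of geometry and rejoins the route at 21.

## Further compounds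

F1 | step 13 | C10 trimethylsilyl ether of 21 | C=C[C@]1(O[Si](C)(C)C)C[C@@H](O[Si](C(C)C)(C(C)C)C(C)C)[C@@H](CCO[Si](C)(C)C(C)(C)C)[C@H](O[Si](C)(C)C(C)(C)C)[C@@H]1/C(C)=C/OCc2ccc(OC)cc2
F2 | step 13 | Δ1(10) trimethylsilyl enol ether of 24 | CC(C)(C)[Si](C)(C)O[C@@H]1/C=C(/C)[C@@H](OCc2ccc(OC)cc2)C/C=C(\O[Si](C)(C)C)C[C@@H](O[Si](C(C)C)(C(C)C)C(C)C)[C@H]1CCO[Si](C)(C)C(C)(C)C
F3 | step 14 | C10 exocyclic methylene analogue of 24 | CC(C)(C)[Si](C)(C)O[C@@H]1/C=C(/C)[C@@H](OCc2ccc(OC)cc2)CCC(=C)C[C@@H](O[Si](C(C)C)(C(C)C)C(C)C)[C@H]1CCO[Si](C)(C)C(C)(C)C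
F4 | step 7 | bis(triethylsilyl) ether of 13 | CC[Si](CC)(CC)OC[C@@]12O[C@@H]1[C@@H](O[Si](C)(C)C(C)(C)C)[C@H](CCO[Si](C)(C)C(C)(C)C)[C@H](O[Si](CC)(CC)CC)C2
F5 | step 7 | C5 ethynyl C10 carbinol, C8 and primary triethylsilyl ethers | CC[Si](CC)(CC)OC[C@]1(O)C[C@@H](O[Si](CC)(CC)CC)[C@@H](CCO[Si](C)(C)C(C)(C)C)[C@H](O[Si](C)(C)C(C)(C)C)[C@@H]1C#C
F6 | step 7 | terminal alkyne triol (desilyl 14) | OC[C@]1(O)C[C@@H](O)[C@@H](CCO[Si](C)(C)C(C)(C)C)[C@H](O[Si](C)(C)C(C)(C)C)[C@@H]1C#C
F7 | step 7 | primary 4-methylbenzenesulfonate of F6 | Cc1ccc(cc1)S(=O)(=O)OC[C@]2(O)C[C@@H](O)[C@@H](CCO[Si](C)(C)C(C)(C)C)[C@H](O[Si](C)(C)C(C)(C)C)[C@@H]2C#C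
F8 | step 12 | (E)-alkenyl pinacol boronate corresponding to 20 | C=C[C@]1(O)C[C@@H](O[Si](C(C)C)(C(C)C)C(C)C)[C@@H](CCO[Si](C)(C)C(C)(C)C)[C@H](O[Si](C)(C)C(C)(C)C)[C@@H]1/C(C)=C/B2OC(C)(C)C(C)(C)O2
A1 | alternative 1 | tricyclic [2+2] photoadduct with bicyclo[2.2.0]hexane (C6 ketone, C8 OTBS, two methyl esters) | O=C1[C@H](CC(=O)OC)[C@H](O[Si](C)(C)C(C)(C)C)C[C@]2(C)[C@H]1[C@@]3(C(=O)OC)CC[C@@H]23
A2 | alternative 1 | methyl 2-[2-(tert-butyldimethylsilyloxy)-4-methyl-6-oxocyclohex-4-en-1-yl]acetate (ring B enone) | O=C1[C@H](CC(=O)OC)[C@H](O[Si](C)(C)C(C)(C)C)CC(C)=C1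
A3 | alternative 1 | methyl cyclobut-1-ene-1-carboxylate | COC(=O)C1=CCC1
A4 | alternative 2 | C10 triethylsilyl ether of the target | C=C1C(=O)O[C@@H]2/C=C(/C)[C@@H](O)CC[C@](C)(O[Si](CC)(CC)CC)C[C@@H](OC(=O)C(C)C)[C@@H]12
A5 | alternative 2 | seco (Z)-vinyl iodide aldehyde (C4 iodide, C3 aldehyde, lactone and ester in place) | C=C1C(=O)O[C@H](/C=C(/C)I)[C@H]1[C@H](OC(=O)C(C)C)C[C@@](C)(O[Si](CC)(CC)CC)CCC=O
A6 | alternative 3 | ten-membered (4Z)-3-hydroxy-10-keto 6,12-lactone, C8 OTBS | C1C(=O)O[C@@H]2/C=C(/C)[C@@H](O)CCC(=O)C[C@@H](O[Si](C)(C)C(C)(C)C)[C@@H]12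
A7 | alternative 3 | lactone-fused cis-decalin 3,4-epoxy-10-ol, C8 OTBS | C[C@]12O[C@H]1CC[C@@]3(O)C[C@@H](O[Si](C)(C)C(C)(C)C)[C@H]4CC(=O)O[C@@H]4[C@@H]23
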